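(The readings come from a simulation for an exercise.)

The ratio of target gained to starting material lost at the first reading of the violet flask is 0.832, a selectivity read with the scatter of the readings.

| setting | violet | flask |
|---|---|---|
| starting material | 1 M | 1.0 M |
| reagent | 0.90 M | 0.900 M |
| second substrate | 0.50 M | 0.500 M |
| remark | the very flask that is asked about, followed so far |  |
| time |  | 10 min |

violet run (percent of the starting material charged)

| time / min | target / % | starting material / % |
|---|---|---|
| 0.667 | 11.4 | 86.3 |
| 1.00 | 16.8 | 80.6 |
| 1.33 | 16.4 | 73.3 |
| 2.50 | 23.2 | 62.4 |
| 3.00 | 22.6 | 57.7 |
| 5.00 | 24.1 | 49.2 |
| 8.00 | 23.0 | 38.5 |

(standard deviation of a reading: 1 percentage point)

- north: change nothing and wait 20 min more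
- south: at 10 min take out 90% of the target then present, then wait 20 min
- south-west: at 10 min add starting material, 50.0% of the amount charged, then wait 20 min

- target taken out counts as made
- additions bring no volume worth counting

- target, in percent of the starting material first charged, at 10 min
- the option that brings most further target ("none" if no option brings more than 2 percentage points) (north / south / south-west / none)
- target present, with what was taken out counted in, in percent of the starting material first charged, after south
- target present, with what was taken out counted in, in percent of the starting material first charged, after south-west

Starting material is lost at 0.205 /min of the charge at the start of the violet run, and between 5.00 min and 8.00 min at 0.0357 /min. That slowing splits in two: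

total slowing: 5.76
from starting material itself: 2.12
from its partner, taken to be the unread reagent: 2.72

Target meanwhile stays flat, at 23.6% on average. If the ratio still holds, making continues and something consumes target just as fast:

making, late: 0.0297 /min
loss constant, taken as proportional to target: 0.126 /min

Read so, with the scatter of the readings and with the loss assumed simple and first order, this gives an estimated half-life of target in the violet flask against whatever consumes it, 5.50 min.

So target at 10 min should lie near 23.6%, or a little under it as making slows. The wait of 20 min is longer than this half-life, so target left in the flask turns over, while target taken out is banked. South should beat north by about 19 percentage points. Whatever extra target south-west makes stays exposed to the same loss, so the pick here is south.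

The forecast differs. It gives 24.5%, 34.3% and 39.3%, and picks south-west: “Reagent is limiting, so adding starting material wins.”

The flask gives 21.7%, and south is best: south brings 10 points, north −3.9 points, south-west −0.99 points. The totals are 31.9% after south and 20.7% after south-west.

    starting material + second substrate → cross product (k = 0.00178 /M/s)
    target ⇌ isomer of the product (K = 2.71, k = 0.00274 /s)
    starting material + reagent → target (k = 0.00441 /M/s)
    reagent ⇌ dormant form (K = 0.655, k = 0.00351 /s)
    second substrate + reagent → second product (k = 0.00223 /M/s)

South stands 14 points above north, against the 19 points reckoned from the estimated half-life of 5.50 min. With that estimated half-life carried unchanged to the neighbouring flask charged with 0.25 M of starting material, target as a share of the starting material charged is reckoned to follow the making rate per starting material charged: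

c(target)/c(starting material charged) ∝ [c(starting material)/c(starting material charged)] · [c(reagent)/c(reagent charged)]

At 10.0 min the neighbouring flask holds starting material 21.8% and reagent 34.8%, against 33.5% and 17.0% in the flask. That is a factor of 1.33, which takes 21.7% to 28.9%. The neighbouring flask holds 27.5% of target.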